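**Retrosynthetic overview**
1. Numbering: carbocycle C1 (tertiary carbinol), C2 (angelate), C3 (lactone O), C4 (ring fusion), C5, C6, C7 (CHMe); Cα is the lactone CHMe carbon; the α face is the face that carries C7–Me.
2. Late stage: the (R)-3-hydroxybutanoyl chain comes from an acetaldehyde aldol on a C1 methyl ketone; the C2 angelate and the C1 hydroxyl come from titanium-mediated opening of a C1–C2 α-epoxide (inversion at C2).
3. The α-epoxide comes from C3–OH-directed epoxidation of the C1=C2 alkene; the γ-lactone comes from oxidation of Cα–CH2OH onto the cis C3–OH.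
4. Key disconnection: the seven-membered carbocycle is cut at C1–C7 and C3–C4 by a formal (4+3) cycloaddition. The feature it rests on is that C3–O, C4–Cα and C7–Me all lie on the α face, at the ends of the C1–C2–C3 unit (siloxyvinyl diazo ester 11) and the C4–C5–C6–C7 unit (E,E-diene 6, Cα from the hydroxy ester 3).
5. Ring order: carbocycle (step 8), epoxide (step 13), lactone (step 14), epoxide opened (step 16).

Key step: step 8

Assumption: the facial sense of Rh2(R-DOSP)4 with diene 6 and of (+)-Ipc2BCl with the methyl ketone is taken to follow their behaviour with simple substrates (terminal attack on conjugated alkenes; methyl ketone enol borinates of this antipode adding to the Si face of aldehydes); if either sense were found reversed, the antipodal reagent would be used.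

**Route**

Step 1
Reactants: 1 (E)-1-bromobut-2-ene
Product: 2 diethyl [(E)-but-2-en-1-yl]phosphonate
Conditions: P(OEt)3 (neat), 140 °C, EtBr distilled off
Reagents that add atoms: triethyl phosphite, CCOP(OCC)OCC
Why: Michaelis–Arbuzov reaction, in which phosphorus attacks the unbranched allylic carbon in SN2 fashion and bromide dealkylates the phosphonium ion, so the E alkene should be kept.

Step 2
Reactants: 3 methyl (S)-3-hydroxy-2-methylpropanoate
Product: 4 methyl (S)-3-(tert-butyldimethylsilyloxy)-2-methylpropanoate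
Conditions: TBSCl, imidazole, DMF, 0 °C to rt
Reagents that add atoms: tert-butyldimethylsilyl chloride, CC(C)(C)[Si](C)(C)Cl
Why: Imidazole-promoted silylation of the primary alcohol, which does not touch the α stereocentre.

Step 3
Reactants: 4 methyl (S)-3-(tert-butyldimethylsilyloxy)-2-methylpropanoate
Product: 5 (S)-3-(tert-butyldimethylsilyloxy)-2-methylpropanal
Conditions: iBu2AlH (1.05 equiv), CH2Cl2, −78 °C; aq. potassium sodium tartrate; used at once
Reagents that add atoms: none
Why: Partial ester reduction, in which the tetrahedral aluminium hemiacetal survives at −78 °C and gives the aldehyde only on work-up, so the labile α centre should be kept if 5 is used directly.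

Step 4
Reactants: 2 diethyl [(E)-but-2-en-1-yl]phosphonate; 5 (S)-3-(tert-butyldimethylsilyloxy)-2-methylpropanal
Product: 6 (R,3E,5E)-1-(tert-butyldimethylsilyloxy)-2-methylhepta-3,5-diene
Conditions: 2, n-BuLi, THF, −78 °C; then 5; then DMPU, −78 °C to rt
Reagents that add atoms: none
Why: Horner–Wadsworth–Emmons olefination with the allyl-stabilised phosphonate anion, which reacts at its α carbon and should give the new alkene E through the reversibly formed anti adduct while the crotyl alkene stays E.

Step 5
Reactants: 7 glycine methyl ester hydrochloride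
Product: 8 methyl diazoacetate
Conditions: NaNO2, cat. H2SO4, H2O/CH2Cl2, −10 to 0 °C; kept as a CH2Cl2 solution
Reagents that add atoms: sodium nitrite, [Na+].[O-]N=O
Why: Diazotisation of the α-amino ester, whose diazonium ion loses the acidic α proton to give the stabilised diazo ester.

Step 6
Reactants: 8 methyl diazoacetate; 9 2-(tert-butyldimethylsilyloxy)acetaldehyde
Product: 10 methyl 4-(tert-butyldimethylsilyloxy)-2-diazo-3-hydroxybutanoate (racemic)
Conditions: DBU (0.2 equiv), MeCN, 0 °C to rt
Reagents that add atoms: none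
Why: Base-catalysed aldol-type addition of the diazoacetate carbanion to the aldehyde; the new carbinol centre is removed in step 7.

Step 7
Reactants: 10 methyl 4-(tert-butyldimethylsilyloxy)-2-diazo-3-hydroxybutanoate
Product: 11 methyl (E)-4-(tert-butyldimethylsilyloxy)-2-diazobut-3-enoate
Conditions: POCl3, Et3N, CH2Cl2, 0 °C; used promptly, stored cold
Reagents that add atoms: none
Why: Dehydration of the β-hydroxy α-diazo ester through its dichlorophosphate, with diazo-assisted loss of the leaving group and anti elimination, which should give the conjugated enol ether with OSi trans to the diazo carbon (the less hindered and more stable E alkene).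

Step 8
Reactants: 6 (R,3E,5E)-1-(tert-butyldimethylsilyloxy)-2-methylhepta-3,5-diene; 11 methyl (E)-4-(tert-butyldimethylsilyloxy)-2-diazobut-3-enoate
Product: 13 methyl 3-(tert-butyldimethylsilyloxy)-4-[(2R)-1-(tert-butyldimethylsilyloxy)propan-2-yl]-7-methylcyclohepta-1,5-diene-1-carboxylate (C3–O/C4 arm/C7–Me all α), via cis-divinylcyclopropane 12 (not isolated)
Conditions: Rh2(R-DOSP)4 (2 mol %), hexanes, −40 °C to rt, 11 (2 equiv) added slowly; then 60 °C
Reagents that add atoms: none
Why: The chiral dirhodium tetracarboxylate (divalent rhodium) takes dinitrogen from 11 to give a donor/acceptor vinylcarbenoid, which adds in a concerted, asynchronous way to the methyl-terminated alkene of 6 (first bond to C7), the siloxyvinyl group ending cis to the remaining alkenyl group in 12. The closest known reaction type is the tandem cyclopropanation/Cope rearrangement of vinyldiazoacetates with dienes, a formal (4+3) cycloaddition. The seven-membered ring closes pericyclically: C1–C7 is made in the cyclopropanation, and the boat [3,3] shift of the cis-divinylcyclopropane breaks the C1–C6 cyclopropane bond and makes C3–C4. C7 is set by stereospecific addition to the E alkene (Me trans to the alkenyl group); C3 and C4 are set by the boat transition state, in which the E substituents of both termini (OSi and the Cα arm) point away from the cyclopropane and so end cis to each other and to C7–Me. The absolute configuration is set by the catalyst, which admits the diene terminus end-on to one face of the carbenoid; the remote Cα centre only has to be matched. The step needs site selection between the two E alkenes and cyclopropanation in preference to allylic C–H insertion; the α-branched silyloxypropyl arm shields C4=C5, and slow addition in a hydrocarbon solvent keeps carbenoid dimerisation down.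

Step 9
Reactants: 13 methyl 3-(tert-butyldimethylsilyloxy)-4-[(2R)-1-(tert-butyldimethylsilyloxy)propan-2-yl]-7-methylcyclohepta-1,5-diene-1-carboxylate
Product: 14 [3α-(tert-butyldimethylsilyloxy)-4α-[(2R)-1-(tert-butyldimethylsilyloxy)propan-2-yl]-7α-methylcyclohepta-1,5-dien-1-yl]methanol
Conditions: iBu2AlH (2.5 equiv), CH2Cl2, −78 °C; aq. potassium sodium tartrate
Reagents that add atoms: none
Why: 1,2-Reduction of the conjugated ester to the primary allylic alcohol, which leaves both alkenes and both silyl ethers in place.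

Step 10
Reactants: 14 the dienyl methanol
Product: 15 [3α-(tert-butyldimethylsilyloxy)-4α-[(2R)-1-(tert-butyldimethylsilyloxy)propan-2-yl]-7α-methylcyclohept-1-en-1-yl]methanol
Conditions: 2-nitrobenzenesulfonohydrazide (excess), Et3N, CH2Cl2, rt
Reagents that add atoms: none
Why: Diimide reduction, a concerted syn transfer of two hydrogens that should be much faster at the cis-disubstituted C5=C6 than at the trisubstituted C1=C2; no stereocentre is formed.

Step 11
Reactants: 15 the cycloheptenyl methanol
Product: 16 4-methoxybenzyl ether of 15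
Conditions: NaH, 4-MeOC6H4CH2Cl, Bu4NI (cat.), THF/DMF, 0 °C to rt
Reagents that add atoms: 4-methoxybenzyl chloride, COc1ccc(CCl)cc1
Why: Williamson etherification, which masks the C1 carbinol so that C3–OH is the only allylic hydroxyl in step 13 and the only primary alcohol oxidised in step 14 is the Cα arm.

Step 12
Reactants: 16 the bis-silyl 4-methoxybenzyl ether
Product: 17 ene-diol with C1–CH2O(4-methoxybenzyl), C3α–OH and Cα–CH2OH
Conditions: Bu4NF (3 equiv), THF, 0 °C to rt
Reagents that add atoms: none
Why: Fluoride cleavage of both silyl ethers, to which the benzyl-type ether is inert.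

Step 13
Reactants: 17 the ene-diol
Product: 18 C1–C2 α-epoxide of 17 (epoxide oxygen cis to C3–OH)
Conditions: VO(acac)2 (5 mol %), t-BuOOH (decane), CH2Cl2, 0 °C to rt
Reagents that add atoms: tert-butyl hydroperoxide, CC(C)(C)OO
Why: Hydroxyl-directed vanadium-catalysed epoxidation, in which the vanadate ester of the allylic C3–OH delivers the peroxide oxygen to the face of C1=C2 syn to C3–O, which sets C1 and C2 on the α face.

Step 14
Reactants: 18 the epoxy diol
Product: 21 epoxy γ-lactone (C3–O–CO–Cα) bearing C1–CH2O(4-methoxybenzyl), via hydroxy aldehyde 19 (not isolated), via lactol 20 (not isolated)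
Conditions: TEMPO (20 mol %), PhI(OAc)2 (2.5 equiv), CH2Cl2, rt
Reagents that add atoms: none
Why: Oxoammonium oxidation, selective for the primary alcohol over the secondary one; the aldehyde closes onto the cis C3–OH and the lactol is oxidised on to the cis-fused lactone under non-basic conditions that should leave Cα unchanged.

Step 15
Reactants: 21 the epoxy lactone 4-methoxybenzyl ether
Product: 22 epoxy lactone with free C1–CH2OH (a 2,3-epoxy alcohol)
Conditions: DDQ, CH2Cl2/pH 7 buffer, 0 °C to rt
Reagents that add atoms: none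
Why: Oxidative cleavage of the electron-rich benzyl ether by hydride abstraction and hydrolysis, to which the epoxide and the lactone are inert.

Step 16
Reactants: 22 the epoxy alcohol; 23 angelic acid [(Z)-2-methylbut-2-enoic acid]
Product: 24 C2β-angelate with C1α-hydroxyl and C1-hydroxymethyl (lactone intact)
Conditions: Ti(OiPr)4 (1.5 equiv), 23 (3 equiv), CH2Cl2, rt
Reagents that add atoms: none
Why: Titanium-mediated opening of a 2,3-epoxy alcohol by a carboxylic acid, in which the titanium chelate of the CH2O alkoxide and the epoxide oxygen directs the carboxylate to the distal secondary carbon C2 in SN2 fashion; C2 is inverted (O on the β face) and C1–O stays α, giving the trans C1–OH/C2–O pair.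

Step 17
Reactants: 24 the angelate diol
Product: 25 C1-formyl α-hydroxy aldehyde
Conditions: SO3·pyridine, DMSO, iPr2NEt, CH2Cl2, 0 °C
Reagents that add atoms: none
Why: Parikh–Doering oxidation of the primary alcohol, which leaves the tertiary hydroxyl alone, does not cleave the glycol and cannot epimerise C1 because C1 bears no hydrogen.

Step 18
Reactants: 25 the α-hydroxy aldehyde
Product: 26 C1-(1-hydroxyethyl) diol (both carbinol epimers)
Conditions: MeTi(OiPr)3 (3 equiv), THF, −40 to 0 °C
Reagents that add atoms: methyltriisopropoxytitanium, C[Ti](OC(C)C)(OC(C)C)OC(C)C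
Why: Chemoselective carbonyl addition of the non-basic methyltitanium reagent, which should react with the aldehyde and not with the lactone or the angelate; the new carbinol centre is removed in step 19, so either epimer serves.

Step 19
Reactants: 26 the secondary/tertiary diol
Product: 27 C1-acetyl α-hydroxy methyl ketone
Conditions: Dess–Martin periodinane, CH2Cl2, 0 °C to rt
Reagents that add atoms: none
Why: Dess–Martin oxidation of the secondary alcohol to the ketone under neutral conditions that should leave the tertiary hydroxyl, the angelate geometry and Cα unchanged.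

Step 20
Reactants: 27 the α-hydroxy methyl ketone
Product: 28 C1-O-triethylsilyl ether of 27
Conditions: Et3SiOTf, 2,6-lutidine, CH2Cl2, −78 to 0 °C
Reagents that add atoms: triethylsilyl trifluoromethanesulfonate, CC[Si](CC)(CC)OS(=O)(=O)C(F)(F)F
Why: Silyl triflate silylation of the hindered tertiary alcohol, which keeps that hydroxyl from consuming the chloroborane in step 21.

Step 21
Reactants: 28 the silyl-protected methyl ketone; 29 acetaldehyde
Product: 30 C1-O-triethylsilyl ether of the target
Conditions: (+)-Ipc2BCl, Et3N, Et2O, −78 to 0 °C; then 29 (excess), −78 to −20 °C; then MeOH, pH 7 buffer, H2O2, 0 °C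
Reagents that add atoms: none
Why: Boron-mediated asymmetric aldol reaction, in which the chloroborane/amine pair enolises only the methyl group (C1 is quaternary; lactone and angelate are not enolised) and the isopinocampheyl groups should steer the closed six-membered transition state to the Si face of acetaldehyde, setting the (R)-carbinol.

Step 22
Reactants: 30 the silyl-protected target
Product: 31 CNP0321985.1 (target)
Conditions: HF·pyridine, pyridine, THF, 0 °C
Reagents that add atoms: none
Why: Buffered fluoride cleavage of the tertiary silyl ether, mild enough that the β-hydroxy ketone, the angelate and the lactone α centre should survive.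

**Compound list**
1 | (E)-1-bromobut-2-ene | C/C=C/CBr | starting material
2 | diethyl [(E)-but-2-en-1-yl]phosphonate | C/C=C/CP(=O)(OCC)OCC | intermediate
3 | methyl (S)-3-hydroxy-2-methylpropanoate | COC(=O)[C@@H](C)CO | starting material
4 | methyl (S)-3-(tert-butyldimethylsilyloxy)-2-methylpropanoate | COC(=O)[C@@H](C)CO[Si](C)(C)C(C)(C)C | intermediate
5 | (S)-3-(tert-butyldimethylsilyloxy)-2-methylpropanal | O=C[C@@H](C)CO[Si](C)(C)C(C)(C)C | intermediate
6 | (R,3E,5E)-1-(tert-butyldimethylsilyloxy)-2-methylhepta-3,5-diene | C/C=C/C=C/[C@@H](C)CO[Si](C)(C)C(C)(C)C | intermediate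
7 | glycine methyl ester hydrochloride | COC(=O)CN.Cl | starting material
8 | methyl diazoacetate | COC(=O)C=[N+]=[N-] | intermediate
9 | 2-(tert-butyldimethylsilyloxy)acetaldehyde | O=CCO[Si](C)(C)C(C)(C)C | starting material
10 | methyl 4-(tert-butyldimethylsilyloxy)-2-diazo-3-hydroxybutanoate (racemic) | COC(=O)C(=[N+]=[N-])C(O)CO[Si](C)(C)C(C)(C)C | intermediate
11 | methyl (E)-4-(tert-butyldimethylsilyloxy)-2-diazobut-3-enoate | COC(=O)C(=[N+]=[N-])/C=C/O[Si](C)(C)C(C)(C)C | intermediate
12 | methyl 1-[(E)-2-(tert-butyldimethylsilyloxy)ethenyl]-2-[(1E,3R)-4-(tert-butyldimethylsilyloxy)-3-methylbut-1-enyl]-3-methylcyclopropane-1-carboxylate (alkenyl groups cis, ring methyl trans to them) | COC(=O)[C@@]1(/C=C/O[Si](C)(C)C(C)(C)C)[C@@H](C)[C@@H]1/C=C/[C@@H](C)CO[Si](C)(C)C(C)(C)C | intermediate (not isolated)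
13 | methyl 3-(tert-butyldimethylsilyloxy)-4-[(2R)-1-(tert-butyldimethylsilyloxy)propan-2-yl]-7-methylcyclohepta-1,5-diene-1-carboxylate (3,4,7-all-cis) | COC(=O)C1=C[C@H](O[Si](C)(C)C(C)(C)C)[C@H]([C@@H](C)CO[Si](C)(C)C(C)(C)C)C=C[C@@H]1C | intermediate
14 | [3α-(tert-butyldimethylsilyloxy)-4α-[(2R)-1-(tert-butyldimethylsilyloxy)propan-2-yl]-7α-methylcyclohepta-1,5-dien-1-yl]methanol | OCC1=C[C@H](O[Si](C)(C)C(C)(C)C)[C@H]([C@@H](C)CO[Si](C)(C)C(C)(C)C)C=C[C@@H]1C | intermediate
15 | [3α-(tert-butyldimethylsilyloxy)-4α-[(2R)-1-(tert-butyldimethylsilyloxy)propan-2-yl]-7α-methylcyclohept-1-en-1-yl]methanol | OCC1=C[C@H](O[Si](C)(C)C(C)(C)C)[C@H]([C@@H](C)CO[Si](C)(C)C(C)(C)C)CC[C@@H]1C | intermediate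
16 | 4-methoxybenzyl ether of 15 | COc1ccc(COCC2=C[C@H](O[Si](C)(C)C(C)(C)C)[C@H]([C@@H](C)CO[Si](C)(C)C(C)(C)C)CC[C@@H]2C)cc1 | intermediate
17 | ene-diol: C1–CH2O(4-methoxybenzyl), C3α–OH, Cα–CH2OH | COc1ccc(COCC2=C[C@H](O)[C@H]([C@@H](C)CO)CC[C@@H]2C)cc1 | intermediate
18 | C1–C2 α-epoxide of 17 | COc1ccc(COC[C@@]23O[C@@H]2[C@H](O)[C@H]([C@@H](C)CO)CC[C@@H]3C)cc1 | intermediate
19 | epoxy hydroxy aldehyde (Cα–CHO, C3α–OH) | COc1ccc(COC[C@@]23O[C@@H]2[C@H](O)[C@H]([C@@H](C)C=O)CC[C@@H]3C)cc1 | intermediate (not isolated)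
20 | epoxy lactol (both anomers) | COc1ccc(COC[C@@]23O[C@@H]2[C@@H]4OC(O)[C@H](C)[C@@H]4CC[C@@H]3C)cc1 | intermediate (not isolated)
21 | epoxy γ-lactone, C1–CH2O(4-methoxybenzyl) | COc1ccc(COC[C@@]23O[C@@H]2[C@@H]4OC(=O)[C@H](C)[C@@H]4CC[C@@H]3C)cc1 | intermediate
22 | epoxy γ-lactone, C1–CH2OH | OC[C@@]12O[C@@H]1[C@@H]3OC(=O)[C@H](C)[C@@H]3CC[C@@H]2C | intermediate
23 | angelic acid, (Z)-2-methylbut-2-enoic acid | C/C=C(/C)C(=O)O | starting material
24 | C2β-angelate, C1α-OH, C1-CH2OH lactone | C/C=C(/C)C(=O)O[C@H]1[C@@H]2OC(=O)[C@H](C)[C@@H]2CC[C@H](C)[C@@]1(O)CO | intermediate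
25 | C2β-angelate, C1α-OH, C1-CHO lactone | C/C=C(/C)C(=O)O[C@H]1[C@@H]2OC(=O)[C@H](C)[C@@H]2CC[C@H](C)[C@@]1(O)C=O | intermediate
26 | C2β-angelate, C1α-OH, C1-CH(OH)CH3 lactone (carbinol epimers) | C/C=C(/C)C(=O)O[C@H]1[C@@H]2OC(=O)[C@H](C)[C@@H]2CC[C@H](C)[C@@]1(O)C(C)O | intermediate
27 | C2β-angelate, C1α-OH, C1-acetyl lactone | C/C=C(/C)C(=O)O[C@H]1[C@@H]2OC(=O)[C@H](C)[C@@H]2CC[C@H](C)[C@@]1(O)C(C)=O | intermediate
28 | C1-O-triethylsilyl ether of 27 | C/C=C(/C)C(=O)O[C@H]1[C@@H]2OC(=O)[C@H](C)[C@@H]2CC[C@H](C)[C@@]1(O[Si](CC)(CC)CC)C(C)=O | intermediate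
29 | acetaldehyde | CC=O | starting material
30 | C1-O-triethylsilyl ether of the target | C/C=C(/C)C(=O)O[C@H]1[C@@H]2OC(=O)[C@H](C)[C@@H]2CC[C@H](C)[C@@]1(O[Si](CC)(CC)CC)C(=O)C[C@@H](C)O | intermediate
31 | CNP0321985.1 | C/C=C(/C)C(=O)O[C@H]1[C@@H]2OC(=O)[C@H](C)[C@@H]2CC[C@H](C)[C@@]1(O)C(=O)C[C@@H](C)O | target

**Step count**
Total: 22 steps. Longest linear sequence: 18 steps (steps 2–4 and 8–22, from 3).

**Steps most likely to fail**

Step 8. The E-disubstituted, methyl-terminated alkene may approach the hindered chiral carbenoid too slowly, so that allylic C–H insertion, carbenoid dimerisation, cyclopropanation of C4=C5 or poor facial discrimination takes over. The fallback delivers the same carbenoid through a tether; it sets out from 5 and comes back at 13. Horner–Wadsworth–Emmons reaction of 5 with triethyl 4-phosphonocrotonate (LiN(SiMe3)2, THF, −78 to 0 °C) would give ethyl (2E,4E,6R)-7-(tert-butyldimethylsilyloxy)-6-methylhepta-2,4-dienoate F1. Reduction with iBu2AlH would give (2E,4E,6R)-7-(tert-butyldimethylsilyloxy)-6-methylhepta-2,4-dien-1-ol F2. Bromoacetyl bromide/NaHCO3 would give the dienyl bromoacetate F3, and N,N'-ditosylhydrazine/DBU the dienyl diazoacetate F4. DBU-catalysed addition of F4 to 9 would give the dienyl 2-diazo-3-hydroxy-4-silyloxybutanoate F5, and POCl3/Et3N the dienyl (E)-2-diazo-4-silyloxybut-3-enoate F6. With Rh2(OAc)4 in CH2Cl2 the carbenoid would be delivered intramolecularly to the allylic-ester alkene (C6=C7 of the route), a process that accepts E alkenes, to give the lactone-fused cis-divinylcyclopropane F7 (not isolated). Its Cope rearrangement would give the lactone-bridged cycloheptadiene F8 (C1 carbonyl tied to C7–CH2O); the diastereomer arising from the other alkene face would be separated here. PhSeNa (from (PhSe)2/NaBH4, DMF, 110 °C) would open the lactone at CH2–O to the phenylselanyl acid F9, Me3SiCHN2 would give its methyl ester F10, and Bu3SnH/AIBN would replace selenium by hydrogen to give 13.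

Step 16. The hindered, weakly nucleophilic α-branched carboxylate may add too slowly, so that isopropoxide transfer from titanium, Z-to-E isomerisation to the tiglate or acyl migration onto the C1 hydroxyls competes. The fallback makes the C2–O bond first and the angelate afterwards by acylation; it sets out from 22 and comes back at 24. Ti(OiPr)4 and levulinic acid would open 22 at C2 to the C2β-levulinate diol F11. 2,2-Dimethoxypropane/PPTS would tie the C1–OH/CH2OH pair as the acetonide F12. Hydrazine acetate would remove the levulinate to give the C2β-alcohol acetonide F13. The mixed anhydride of 23 with 2,4,6-trichlorobenzoyl chloride (Et3N, toluene, 80 °C; Yamaguchi esterification) would give the angelate acetonide F14, and aqueous acetic acid would remove the acetonide to give 24.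

Step 21. Facial discrimination at acetaldehyde by the hindered α-quaternary enol borinate may be incomplete, so that both carbinol epimers form. The fallback sets the carbinol with a catalyst after the C–C bond is made; it sets out from 28 and comes back at 30. Aldol addition with achiral (c-C6H11)2BCl/Et3N and 29 would give the epimeric β-hydroxy ketone mixture F15. MsCl/Et3N followed by DBU would give the (E)-but-2-enoyl ketone F16. Copper-catalysed enantioselective β-borylation (CuCl, NaOtBu, the Josiphos antipode that gives the R boronate, B2pin2, MeOH, THF) would give the β-boryl ketone F17, the disubstituted enone reacting ahead of the trisubstituted angelate. NaBO3·4H2O would oxidise C–B to C–OH with retention to give 30.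

**Further compounds**
F1 | step 8 | ethyl (2E,4E,6R)-7-(tert-butyldimethylsilyloxy)-6-methylhepta-2,4-dienoate | CCOC(=O)/C=C/C=C/[C@@H](C)CO[Si](C)(C)C(C)(C)C
F2 | step 8 | (2E,4E,6R)-7-(tert-butyldimethylsilyloxy)-6-methylhepta-2,4-dien-1-ol | OC/C=C/C=C/[C@@H](C)CO[Si](C)(C)C(C)(C)C
F3 | step 8 | (2E,4E,6R)-7-(tert-butyldimethylsilyloxy)-6-methylhepta-2,4-dienyl bromoacetate | BrCC(=O)OC/C=C/C=C/[C@@H](C)CO[Si](C)(C)C(C)(C)C
F4 | step 8 | (2E,4E,6R)-7-(tert-butyldimethylsilyloxy)-6-methylhepta-2,4-dienyl diazoacetate | [N-]=[N+]=CC(=O)OC/C=C/C=C/[C@@H](C)CO[Si](C)(C)C(C)(C)C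
F5 | step 8 | dienyl 4-(tert-butyldimethylsilyloxy)-2-diazo-3-hydroxybutanoate (carbinol epimers) | [N-]=[N+]=C(C(O)CO[Si](C)(C)C(C)(C)C)C(=O)OC/C=C/C=C/[C@@H](C)CO[Si](C)(C)C(C)(C)C
F6 | step 8 | dienyl (E)-4-(tert-butyldimethylsilyloxy)-2-diazobut-3-enoate | [N-]=[N+]=C(/C=C/O[Si](C)(C)C(C)(C)C)C(=O)OC/C=C/C=C/[C@@H](C)CO[Si](C)(C)C(C)(C)C
F7 | step 8 | lactone-fused cis-divinylcyclopropane (3-oxabicyclo[3.1.0]hexan-2-one, not isolated) | O=C1OC[C@H]2[C@H](/C=C/[C@@H](C)CO[Si](C)(C)C(C)(C)C)[C@@]12/C=C/O[Si](C)(C)C(C)(C)C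
F8 | step 8 | lactone-bridged cycloheptadiene (C1–CO–O–CH2–C7; C3–O, C4 arm and C7–CH2 all α) | O=C1OC[C@H]2C=C[C@@H]([C@@H](C)CO[Si](C)(C)C(C)(C)C)[C@@H](O[Si](C)(C)C(C)(C)C)C=C12
F9 | step 8 | 7α-(phenylselanylmethyl) analogue of 13 as the free carboxylic acid | OC(=O)C1=C[C@H](O[Si](C)(C)C(C)(C)C)[C@H]([C@@H](C)CO[Si](C)(C)C(C)(C)C)C=C[C@@H]1C[Se]c2ccccc2
F10 | step 8 | 7α-(phenylselanylmethyl) analogue of 13 (methyl ester) | COC(=O)C1=C[C@H](O[Si](C)(C)C(C)(C)C)[C@H]([C@@H](C)CO[Si](C)(C)C(C)(C)C)C=C[C@@H]1C[Se]c2ccccc2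
F11 | step 16 | C2β-levulinate, C1α-OH, C1-CH2OH lactone | CC(=O)CCC(=O)O[C@H]1[C@@H]2OC(=O)[C@H](C)[C@@H]2CC[C@H](C)[C@@]1(O)CO
F12 | step 16 | C2β-levulinate, C1-O/CH2-O acetonide | CC(=O)CCC(=O)O[C@H]1[C@@H]2OC(=O)[C@H](C)[C@@H]2CC[C@H](C)[C@@]13COC(C)(C)O3
F13 | step 16 | C2β-alcohol, C1-O/CH2-O acetonide | O[C@H]1[C@@H]2OC(=O)[C@H](C)[C@@H]2CC[C@H](C)[C@@]13COC(C)(C)O3
F14 | step 16 | C2β-angelate, C1-O/CH2-O acetonide | C/C=C(/C)C(=O)O[C@H]1[C@@H]2OC(=O)[C@H](C)[C@@H]2CC[C@H](C)[C@@]13COC(C)(C)O3
F15 | step 21 | 30 together with its carbinol epimer | C/C=C(/C)C(=O)O[C@H]1[C@@H]2OC(=O)[C@H](C)[C@@H]2CC[C@H](C)[C@@]1(O[Si](CC)(CC)CC)C(=O)CC(C)O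
F16 | step 21 | C1-[(E)-but-2-enoyl] ketone, C1-O-triethylsilyl | C/C=C(/C)C(=O)O[C@H]1[C@@H]2OC(=O)[C@H](C)[C@@H]2CC[C@H](C)[C@@]1(O[Si](CC)(CC)CC)C(=O)/C=C/C
F17 | step 21 | C1-[(3R)-3-(pinacolatoboryl)butanoyl] ketone, C1-O-triethylsilyl | C/C=C(/C)C(=O)O[C@H]1[C@@H]2OC(=O)[C@H](C)[C@@H]2CC[C@H](C)[C@@]1(O[Si](CC)(CC)CC)C(=O)C[C@@H](C)B3OC(C)(C)C(C)(C)O3
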